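**Retrosynthetic overview**

1. Target 20 comes from dibenzyl ketone 19 by hydrogenolysis of the ring C aryl benzyl ether and the C4 benzyloxymethyl ether.
2. The strategy rests on ring A, a 1-acyl-3-hydroxy-4-methoxybenzene joined through the ketone carbon to C3 of tetrahydrofuran ring B. Its C(OH), C(OMe) and the two following CH map onto C2, C3, C4 and C5 of 3-methoxyfuran 17, and its acyl-bearing carbon and the CH between acyl and hydroxyl map onto the alkyne of terminal ynone 16. Two ring A C–C bonds are therefore cut (Diels–Alder reaction, then bridge opening).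
3. Ynone 16 comes from Weinreb amide 14 and ester 13. The C4 CH2OBn group comes from a vinyl group added by copper catalysis anti to the C5 aryl of dihydrofuran ester 7, and C3 is set by equilibration.
4. Ring B (7) comes from ring-closing metathesis of ether 6, made from (S)-allylic alcohol 4 (lipase resolution of 3) and bromomethyl acrylate 5; 3 comes from aldehyde 1 and vinyl Grignard reagent 2.
5. Ring order: ring C is bought with 1, ring B is closed in step 4, ring A is built last in step 10.

Key step: step 10

Remark: ring B is numbered O1, C2 (CH2), C3 (carbonyl-bearing), C4 (one-carbon substituent), C5 (aryl-bearing); CIP analysis of the given SMILES gives (3S,4R,5S) with the three substituents all-trans, and 3-methoxyfuran is taken as a purchasable reagent.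

**Route**

Step 1
Reactants: 1 3-benzyloxy-4-methoxybenzaldehyde; 2 vinylmagnesium bromide
Product: 3 rac-1-[3-(benzyloxy)-4-methoxyphenyl]prop-2-en-1-ol
Conditions: THF, −78 → 0 °C; aq NH4Cl; chromatography on Et3N-deactivated silica
Reagents that add atoms: none
Why: Grignard 1,2-addition to the aryl aldehyde should give the racemic allylic alcohol, and the non-acidic work-up is meant to prevent ionisation and allylic transposition of this electron-rich benzylic alcohol.

Step 2
Reactants: 3 rac-1-[3-(benzyloxy)-4-methoxyphenyl]prop-2-en-1-ol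
Product: 4 (S)-1-[3-(benzyloxy)-4-methoxyphenyl]prop-2-en-1-ol
Conditions: Novozym 435 (immobilised Candida antarctica lipase B), vinyl acetate, MTBE, 4 Å MS, 30 °C, run just past half conversion
Reagents that add atoms: none
Why: Lipase-catalysed kinetic resolution by enantioselective transesterification should acetylate the (R)-alcohol (aryl as the large and vinyl as the medium group in the Kazlauskas model) and leave the (S)-alcohol, which fixes C5 of ring B for the whole route.

Step 3
Reactants: 4 (S)-1-[3-(benzyloxy)-4-methoxyphenyl]prop-2-en-1-ol; 5 methyl 2-(bromomethyl)acrylate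
Product: 6 methyl 2-({[(1S)-1-[3-(benzyloxy)-4-methoxyphenyl]prop-2-en-1-yl]oxy}methyl)prop-2-enoate
Conditions: NaH, THF, 0 °C; then 5, 0 °C → rt
Reagents that add atoms: none
Why: Williamson-type O-allylation of the sodium alkoxide by the 2-(bromomethyl)acrylate (direct or SN2' displacement, both giving the same ether) does not touch the carbinol C–O bond, so the (S) centre should be retained.

Step 4
Reactants: 6 methyl 2-({[(1S)-1-[3-(benzyloxy)-4-methoxyphenyl]prop-2-en-1-yl]oxy}methyl)prop-2-enoate
Product: 7 methyl (5S)-5-[3-(benzyloxy)-4-methoxyphenyl]-2,5-dihydrofuran-3-carboxylate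
Conditions: second-generation Grubbs catalyst RuCl2(=CHPh)(PCy3)(H2IMes) (5 mol %), CH2Cl2, 40 °C
Reagents that add atoms: none
Why: Ring-closing olefin metathesis between the vinyl group and the 1,1-disubstituted acrylate alkene should close the five-membered ring B as the 2,5-dihydrofuran-3-carboxylate with loss of ethene, a well-used route to this heterocycle.

Step 5
Reactants: 7 methyl (5S)-5-[3-(benzyloxy)-4-methoxyphenyl]-2,5-dihydrofuran-3-carboxylate; 2 vinylmagnesium bromide
Product: 10 methyl (3S,4S,5S)-5-[3-(benzyloxy)-4-methoxyphenyl]-4-ethenyltetrahydrofuran-3-carboxylate, via silyl ketene acetal 8 (not isolated), via 3,4-cis ester 9 (not isolated)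
Conditions: CuBr·SMe2 (10 mol %), TMSCl, THF, −78 → −40 °C; aq NH4Cl; crude ester then NaOMe, MeOH, rt
Reagents that add atoms: none
Why: Copper-catalysed, chlorosilane-accelerated conjugate addition of the vinyl Grignard reagent to the cyclic enoate should deliver vinyl to C4 on the face anti to the adjacent C5 aryl group (4,5-trans), and methoxide equilibration of the ester α-carbon C3 should then place the ester trans to the C4 vinyl group as the thermodynamically preferred all-trans isomer.

Step 6
Reactants: 10 methyl (3S,4S,5S)-5-[3-(benzyloxy)-4-methoxyphenyl]-4-ethenyltetrahydrofuran-3-carboxylate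
Product: 12 methyl (3S,4R,5S)-5-[3-(benzyloxy)-4-methoxyphenyl]-4-(hydroxymethyl)tetrahydrofuran-3-carboxylate, via aldehyde 11 (not isolated)
Conditions: K2OsO4·2H2O (2 mol %), NaIO4, 2,6-lutidine, dioxane–H2O, rt; extract; then NaBH4, MeOH, −20 °C
Reagents that add atoms: sodium periodate (oxygen donor, relayed by the osmium catalyst), [Na+].[O-]I(=O)(=O)=O
Why: Lemieux–Johnson oxidative cleavage of the terminal alkene followed by sodium borohydride reduction of the crude aldehyde should give the primary alcohol beside the untouched methyl ester, the lutidine buffer and low temperature guarding C4, which already holds its more stable trans,trans arrangement.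

Step 7
Reactants: 12 methyl (3S,4R,5S)-5-[3-(benzyloxy)-4-methoxyphenyl]-4-(hydroxymethyl)tetrahydrofuran-3-carboxylate
Product: 13 methyl (3S,4R,5S)-5-[3-(benzyloxy)-4-methoxyphenyl]-4-(benzyloxymethyl)tetrahydrofuran-3-carboxylate
Conditions: 2-benzyloxy-1-methylpyridinium triflate, MgO, PhCF3, 83 °C
Reagents that add atoms: 2-benzyloxy-1-methylpyridinium trifluoromethanesulfonate, C[n+]1ccccc1OCc1ccccc1.[O-]S(=O)(=O)C(F)(F)F
Why: Benzyl transfer from the 2-benzyloxypyridinium salt (Dudley benzylation) runs under near-neutral conditions, so the γ-hydroxy ester should be etherified without the C3 epimerisation that alkoxide conditions would drive into the cis-fused bicyclic lactone.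

Step 8
Reactants: 13 methyl (3S,4R,5S)-5-[3-(benzyloxy)-4-methoxyphenyl]-4-(benzyloxymethyl)tetrahydrofuran-3-carboxylate
Product: 14 (3S,4R,5S)-5-[3-(benzyloxy)-4-methoxyphenyl]-4-(benzyloxymethyl)-N-methoxy-N-methyltetrahydrofuran-3-carboxamide
Conditions: MeNH(OMe)·HCl, iPrMgCl, THF, −20 → 0 °C
Reagents that add atoms: N,O-dimethylhydroxylamine hydrochloride, CNOC.Cl
Why: Aminolysis of the methyl ester by the chloromagnesium amide of N,O-dimethylhydroxylamine (Weinreb amide formation) should give the amide, and since C3 already has its stable trans configuration no stereochemical loss is expected.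

Step 9
Reactants: 14 (3S,4R,5S)-5-[3-(benzyloxy)-4-methoxyphenyl]-4-(benzyloxymethyl)-N-methoxy-N-methyltetrahydrofuran-3-carboxamide; 15 ethynylmagnesium bromide
Product: 16 1-[(3S,4R,5S)-5-[3-(benzyloxy)-4-methoxyphenyl]-4-(benzyloxymethyl)tetrahydrofuran-3-yl]prop-2-yn-1-one
Conditions: THF, 0 °C → rt; inverse quench into cold 1 M aq NaHSO4; used promptly
Reagents that add atoms: none
Why: Addition of the alkynyl Grignard reagent to the Weinreb amide stops at the chelated tetrahedral intermediate (Weinreb ketone synthesis), and the inverse acidic quench should release the terminal ynone while keeping the liberated hydroxylamine protonated so that it cannot add to the ynone.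

Step 10
Reactants: 16 1-[(3S,4R,5S)-5-[3-(benzyloxy)-4-methoxyphenyl]-4-(benzyloxymethyl)tetrahydrofuran-3-yl]prop-2-yn-1-one; 17 3-methoxyfuran
Product: 19 [(3S,4R,5S)-5-[3-(benzyloxy)-4-methoxyphenyl]-4-(benzyloxymethyl)tetrahydrofuran-3-yl](3-hydroxy-4-methoxyphenyl)methanone, via oxanorbornadiene 18 (not isolated)
Conditions: 17 (3 equiv), toluene, 50 °C, dark; evaporate; then CSA (10 mol %), dry CH2Cl2, 0 °C → rt
Reagents that add atoms: none
Why: The methoxy group raises the HOMO of the furan and makes C2 its most nucleophilic terminus, so a polar, asynchronous [4+2] cycloaddition (normal-electron-demand Diels–Alder reaction) joins furan C2 to the terminal alkyne carbon and furan C5 to the acyl-bearing alkyne carbon, giving 7-oxanorbornadiene 18. The closest known reaction type is the Diels–Alder reaction of alkoxyfurans with alkynones and alkynoates followed by acid-induced opening of the oxygen bridge to a phenol. Ring A is closed by the intermolecular cycloaddition itself, which forms both of its new carbon–carbon bonds in a six-membered ring, and anhydrous acid then cleaves the bridge C–O bond at the former furan C5, whose cation is conjugated with the methoxy enol ether, after which loss of the proton from the former furan C2 aromatises the ring and leaves the hydroxyl on that carbon, ortho to methoxy. No lasting stereocentre is created: the two bridgehead centres of 18 are erased on aromatisation, and C3, C4 and C5 of ring B are spectators, C3 (α to the ketone) already holding its stable trans configuration. The selectivity needed is regiochemical, in both the cycloaddition and the bridge opening, and the single methoxy group directs both, giving hydroxyl meta and methoxy para to the acyl group. Thermal cycloaddition without Lewis acid is chosen to disfavour open-chain conjugate alkylation of the furan, and the acid is kept catalytic, anhydrous and cold so that the enol ether is not hydrolysed and the C5 benzylic ether of ring B does not ionise.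

Step 11
Reactants: 19 [(3S,4R,5S)-5-[3-(benzyloxy)-4-methoxyphenyl]-4-(benzyloxymethyl)tetrahydrofuran-3-yl](3-hydroxy-4-methoxyphenyl)methanone
Product: 20 [(3S,4R,5S)-4-(hydroxymethyl)-5-(3-hydroxy-4-methoxyphenyl)tetrahydrofuran-3-yl](3-hydroxy-4-methoxyphenyl)methanone (CNP0234761.1)
Conditions: H2 (1 atm), 10% Pd/C, EtOAc–MeOH, rt, stopped at full debenzylation
Reagents that add atoms: none
Why: Catalytic hydrogenolysis of the aryl and the alkyl benzyl ether over palladium on carbon in a neutral solvent should free both hydroxyl groups, and the electron-rich aryl ketone and the cyclic benzylic ether are expected to survive if the reaction is stopped in time.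

**Compound list**

1 | 3-benzyloxy-4-methoxybenzaldehyde | COc1ccc(C=O)cc1OCc1ccccc1 | starting material
2 | vinylmagnesium bromide | C=C[Mg]Br | starting material
3 | rac-1-[3-(benzyloxy)-4-methoxyphenyl]prop-2-en-1-ol | C=CC(O)c1ccc(OC)c(OCc2ccccc2)c1 | intermediate
4 | (S)-1-[3-(benzyloxy)-4-methoxyphenyl]prop-2-en-1-ol | C=C[C@H](O)c1ccc(OC)c(OCc2ccccc2)c1 | intermediate
5 | methyl 2-(bromomethyl)acrylate | C=C(CBr)C(=O)OC | starting material
6 | methyl 2-({[(1S)-1-[3-(benzyloxy)-4-methoxyphenyl]prop-2-en-1-yl]oxy}methyl)prop-2-enoate | C=C[C@@H](c1ccc(OC)c(OCc2ccccc2)c1)OCC(=C)C(=O)OC | intermediate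
7 | methyl (5S)-5-[3-(benzyloxy)-4-methoxyphenyl]-2,5-dihydrofuran-3-carboxylate | COC(=O)C1=C[C@@H](c2ccc(OC)c(OCc3ccccc3)c2)OC1 | intermediate
8 | trimethylsilyl ketene acetal of the (4S,5S)-4-ethenyl ester (silyl enol ether of 10, exocyclic C3=C) | COC(O[Si](C)(C)C)=C1CO[C@H](c2ccc(OC)c(OCc3ccccc3)c2)[C@H]1C=C | intermediate (not isolated)
9 | methyl (3R,4S,5S)-5-[3-(benzyloxy)-4-methoxyphenyl]-4-ethenyltetrahydrofuran-3-carboxylate (3,4-cis, 4,5-trans) | COC(=O)[C@H]1CO[C@H](c2ccc(OC)c(OCc3ccccc3)c2)[C@H]1C=C | intermediate (not isolated)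
10 | methyl (3S,4S,5S)-5-[3-(benzyloxy)-4-methoxyphenyl]-4-ethenyltetrahydrofuran-3-carboxylate (all-trans) | COC(=O)[C@@H]1CO[C@H](c2ccc(OC)c(OCc3ccccc3)c2)[C@H]1C=C | intermediate
11 | methyl (3S,4S,5S)-5-[3-(benzyloxy)-4-methoxyphenyl]-4-formyltetrahydrofuran-3-carboxylate | COC(=O)[C@@H]1CO[C@H](c2ccc(OC)c(OCc3ccccc3)c2)[C@H]1C=O | intermediate (not isolated)
12 | methyl (3S,4R,5S)-5-[3-(benzyloxy)-4-methoxyphenyl]-4-(hydroxymethyl)tetrahydrofuran-3-carboxylate | COC(=O)[C@@H]1CO[C@H](c2ccc(OC)c(OCc3ccccc3)c2)[C@H]1CO | intermediate
13 | methyl (3S,4R,5S)-5-[3-(benzyloxy)-4-methoxyphenyl]-4-(benzyloxymethyl)tetrahydrofuran-3-carboxylate | COC(=O)[C@@H]1CO[C@H](c2ccc(OC)c(OCc3ccccc3)c2)[C@H]1COCc1ccccc1 | intermediate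
14 | (3S,4R,5S)-5-[3-(benzyloxy)-4-methoxyphenyl]-4-(benzyloxymethyl)-N-methoxy-N-methyltetrahydrofuran-3-carboxamide | CON(C)C(=O)[C@@H]1CO[C@H](c2ccc(OC)c(OCc3ccccc3)c2)[C@H]1COCc1ccccc1 | intermediate
15 | ethynylmagnesium bromide | C#C[Mg]Br | starting material
16 | 1-[(3S,4R,5S)-5-[3-(benzyloxy)-4-methoxyphenyl]-4-(benzyloxymethyl)tetrahydrofuran-3-yl]prop-2-yn-1-one | C#CC(=O)[C@@H]1CO[C@H](c2ccc(OC)c(OCc3ccccc3)c2)[C@H]1COCc1ccccc1 | intermediate
17 | 3-methoxyfuran | COc1ccoc1 | starting material
18 | 5-acyl-2-methoxy-7-oxabicyclo[2.2.1]hepta-2,5-diene carrying the ring B unit of 16 on the ketone (bridgehead diastereomer mixture) | COC1=CC2OC1C=C2C(=O)[C@@H]1CO[C@H](c2ccc(OC)c(OCc3ccccc3)c2)[C@H]1COCc1ccccc1 | intermediate (not isolated)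
19 | [(3S,4R,5S)-5-[3-(benzyloxy)-4-methoxyphenyl]-4-(benzyloxymethyl)tetrahydrofuran-3-yl](3-hydroxy-4-methoxyphenyl)methanone | COc1ccc(C(=O)[C@@H]2CO[C@H](c3ccc(OC)c(OCc4ccccc4)c3)[C@H]2COCc2ccccc2)cc1O | intermediate
20 | [(3S,4R,5S)-4-(hydroxymethyl)-5-(3-hydroxy-4-methoxyphenyl)tetrahydrofuran-3-yl](3-hydroxy-4-methoxyphenyl)methanone | COc1ccc(C(=O)[C@@H]2CO[C@H](c3ccc(OC)c(O)c3)[C@H]2CO)cc1O | target

**Step count**

Total: 11 steps. Longest linear sequence: 11 steps (1 → 20).

**Steps most likely to fail**

1. Step 10. The furan may attack the ynone as a carbon nucleophile without closing the ring (open-chain conjugate alkylation), the cycloaddition may take the reverse orientation, the enol ether of 18 may hydrolyse to a bridged ketone in place of bridge opening, or the terminal ynone may polymerise on heating. The fallback sets out from Weinreb amide 14 and returns at target 20, and it attaches ring A preformed. Bromine–lithium exchange on purchased 2-(benzyloxy)-4-bromo-1-methoxybenzene (n-BuLi, THF, −78 °C) would give [3-(benzyloxy)-4-methoxyphenyl]lithium F1. Addition of it to 14 (Weinreb ketone synthesis) would give the tribenzyl ketone [(3S,4R,5S)-5-[3-(benzyloxy)-4-methoxyphenyl]-4-(benzyloxymethyl)tetrahydrofuran-3-yl][3-(benzyloxy)-4-methoxyphenyl]methanone F2. Hydrogenolysis of its three benzyl ethers (H2, Pd/C, EtOAc) would give 20.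

2. Step 5. The basic Grignard reagent may deprotonate the doubly activated C5–H of 7 in competition with conjugate addition, with loss of the stereocentre and drift towards the furan. Facial selectivity at C4 may be incomplete, and during the methoxide equilibration the ring oxygen may be expelled by β-elimination from the C3 enolate. The fallback sets out from 7 and returns at aldehyde 11, which is then reduced as in the second half of step 6. It replaces the organometallic addition by a neutral radical one: benzophenone-sensitised photoaddition of 1,3-dioxolane (as solvent, 350 nm), in which the dioxolanyl radical (a masked formyl group) should add to C4 anti to the C5 aryl group. This would give methyl (3S,4S,5S)-5-[3-(benzyloxy)-4-methoxyphenyl]-4-(1,3-dioxolan-2-yl)tetrahydrofuran-3-carboxylate F3 together with its 3,4-cis epimer methyl (3R,4S,5S)-5-[3-(benzyloxy)-4-methoxyphenyl]-4-(1,3-dioxolan-2-yl)tetrahydrofuran-3-carboxylate F4. NaOMe in MeOH should converge F4 on F3, and mild acetal hydrolysis of F3 (PPTS, wet acetone, 50 °C) would give 11.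

3. Step 11. While the slower alkyl benzyl ether is still being cleaved, the aryl ketone may be hydrogenated to the benzylic alcohol or methylene compound, or the C5–O1 benzylic ether bond of ring B may be opened by hydrogenolysis. The fallback sets out from 19 and returns at 20 by a non-reductive cleavage: BCl3 with pentamethylbenzene as benzyl cation scavenger, CH2Cl2, −78 °C, MeOH quench, which should remove both benzyl groups without hydrogen; no new compound arises (entry F0).

**Further compounds**

F1 | step 10 | [3-(benzyloxy)-4-methoxyphenyl]lithium | [Li]c1ccc(OC)c(OCc2ccccc2)c1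
F2 | step 10 | [(3S,4R,5S)-5-[3-(benzyloxy)-4-methoxyphenyl]-4-(benzyloxymethyl)tetrahydrofuran-3-yl][3-(benzyloxy)-4-methoxyphenyl]methanone | COc1ccc(C(=O)[C@@H]2CO[C@H](c3ccc(OC)c(OCc4ccccc4)c3)[C@H]2COCc2ccccc2)cc1OCc1ccccc1
F3 | step 5 | methyl (3S,4S,5S)-5-[3-(benzyloxy)-4-methoxyphenyl]-4-(1,3-dioxolan-2-yl)tetrahydrofuran-3-carboxylate | COC(=O)[C@@H]1CO[C@H](c2ccc(OC)c(OCc3ccccc3)c2)[C@H]1C1OCCO1
F4 | step 5 | methyl (3R,4S,5S)-5-[3-(benzyloxy)-4-methoxyphenyl]-4-(1,3-dioxolan-2-yl)tetrahydrofuran-3-carboxylate | COC(=O)[C@H]1CO[C@H](c2ccc(OC)c(OCc3ccccc3)c2)[C@H]1C1OCCO1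
F0 | step 11 | none | none
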